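Ring A (C1 chain-bearing CH, C2 methylene-bearing carbon, C3 and C5 the CHBr carbons, C4, C6 the CMe2 carbon) is disconnected at C4–C5: C3 and C5 are 1,3-related across C4 and C5 sits on quaternary C6, so a C3 ketone and a C5 carbinol are an aldol pair whose aldehyde cannot enolise. One intramolecular Mukaiyama-type aldol closes ring A, forms C4–C5 and sets the C5 oxygen cis to the C1 chain. Its precursor is an acyclic δ-keto aldehyde from (S)-linalool with C1 already set, a methyl ketone (C3, C4) and a neopentyl aldehyde (C5). Both oxygens are later replaced by bromine with inversion.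

Key step: step 9

Assumption: the D-allo-threonine-derived oxazaborolidinone of step 6 is taken to expose the C1 Re face of enone 5; if a test run shows the opposite sense, its enantiomer from L-allo-threonine is used and nothing else changes.

Step 1
Reactants: 1 (S)-linalool
Product: 2 triethyl{[(3S)-3,7-dimethylocta-1,6-dien-3-yl]oxy}silane
Conditions: TESOTf, 2,6-lutidine, CH2Cl2, −78 → 0 °C
Reagents that add atoms: triethylsilyl trifluoromethanesulfonate, CC[Si](CC)(CC)OS(=O)(=O)C(F)(F)F
Why: Silylation of the hindered tertiary allylic alcohol with a silyl triflate and a hindered pyridine base is standard, leaves the C3' centre untouched and masks the hydroxyl that would otherwise add to the later enone.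

Step 2
Reactants: 2 (S)-linalool triethylsilyl ether
Product: 3 (4S)-4-methyl-4-(triethylsilyloxy)hex-5-enal
Conditions: O3 (1 equiv), CH2Cl2–MeOH, NaHCO3, −78 °C; then Me2S, −78 °C → rt
Reagents that add atoms: ozone, [O-][O+]=O
Why: Chemoselective ozonolysis, since ozone attacks the electron-rich trisubstituted alkene far faster than the monosubstituted vinyl group beside the silyloxy-bearing quaternary carbon, and reductive work-up gives the aldehyde whose carbonyl carbon becomes C1.

Step 3
Reactants: 3 (4S)-4-methyl-4-(triethylsilyloxy)hex-5-enal; 4 1-(triphenylphosphoranylidene)propan-2-one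
Product: 5 (3E,7S)-7-methyl-7-(triethylsilyloxy)nona-3,8-dien-2-one
Conditions: CH2Cl2, rt → 40 °C
Reagents that add atoms: none
Why: Wittig olefination with the stabilised acetyl ylide is (E)-selective and gives the enone whose β-carbon is the future C1.

Step 4
Reactants: 6 2-methylpropanoyl chloride; 7 ethanethiol
Product: 8 S-ethyl 2-methylpropanethioate
Conditions: Et3N, CH2Cl2, 0 °C
Reagents that add atoms: none
Why: Acylation of the thiol by the acid chloride in the presence of an amine base gives the thioester needed for the ketene acetal.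

Step 5
Reactants: 8 S-ethyl 2-methylpropanethioate
Product: 9 {[1-(ethylsulfanyl)-2-methylprop-1-en-1-yl]oxy}trimethylsilane
Conditions: LiN(i-Pr)2, THF, −78 °C; TMSCl
Reagents that add atoms: chlorotrimethylsilane, C[Si](C)(C)Cl
Why: Enolisation of the thioester and O-silylation give the ketene S,O-acetal, which has no E/Z issue because both substituents on the nucleophilic carbon are methyl.

Step 6
Reactants: 5 (3E,7S)-7-methyl-7-(triethylsilyloxy)nona-3,8-dien-2-one; 9 ketene S,O-acetal
Product: 10 S-ethyl (3R,6S)-2,2,6-trimethyl-3-(2-oxopropyl)-6-(triethylsilyloxy)oct-7-enethioate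
Conditions: 10 mol % (R)-4-[(R)-1-(2-naphthoyloxy)ethyl]-2-phenyl-3-tosyl-1,3,2-oxazaborolidin-5-one (from the N-tosyl-O-aroyl-D-allo-threonine and PhBCl2), 2,6-diisopropylphenol, t-BuOMe, CH2Cl2, −78 °C
Reagents that add atoms: none
Why: Chiral-Lewis-acid-catalysed Mukaiyama–Michael addition in which the boron catalyst binds the enone carbonyl and shields one face of the β-carbon, so the dimethylketene acetal adds to the C1 Re face and sets C1 (R) under catalyst control without influence from the remote C3' centre, while the phenol traps the silyl group and suppresses the achiral silyl-cation pathway.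

Step 7
Reactants: 10 thioester ketone
Product: 11 (3R,6S)-3-(2-hydroxypropyl)-2,2,6-trimethyl-6-(triethylsilyloxy)oct-7-en-1-ol
Conditions: LiAlH4, THF, 0 °C → rt; NaOH (aq) work-up
Reagents that add atoms: none
Why: Hydride reduction takes the hindered thioester to the neopentyl alcohol and the ketone to the secondary alcohol in one operation, the new carbinol epimers being irrelevant because that carbon is re-oxidised.

Step 8
Reactants: 11 diol
Product: 12 (3R,6S)-2,2,6-trimethyl-3-(2-oxopropyl)-6-(triethylsilyloxy)oct-7-enal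
Conditions: (COCl)2, DMSO, CH2Cl2, −78 °C; Et3N, → 0 °C
Reagents that add atoms: none
Why: Double Swern oxidation activates both hydroxyls before the base is added, so ketone and aldehyde form together without lactol formation, and C1, being β to both carbonyls, cannot epimerise.

Step 9
Reactants: 12 δ-keto aldehyde
Product: 14 (3S,5R)-4,4-dimethyl-5-[(3S)-3-methyl-3-(triethylsilyloxy)pent-4-en-1-yl]-3-(trimethylsilyloxy)cyclohexan-1-one, via C4 enol silane aldehyde 13 (not isolated)
Conditions: i-Pr2NEt (1.6 equiv), TMSOTf (1.3 equiv), CH2Cl2 (0.02 M), −78 → −20 °C; NaHCO3 (aq)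
Reagents that add atoms: trimethylsilyl trifluoromethanesulfonate, C[Si](C)(C)OS(=O)(=O)C(F)(F)F
Why: The amine and the silyl triflate convert the methyl ketone in the flask into its less substituted enol silane (C3=C4), the silyl triflate activates the C5 aldehyde as a silyloxocarbenium ion, C4 adds to C5 and silyl transfer leaves the C3 ketone and the C5 trimethylsilyl ether, the closest known type being the one-pot silyl triflate/amine enol silane formation–Mukaiyama aldol, here run intramolecularly. Ring A closes in the 6-(enolendo)-exo-trig mode, since the enol double bond C3=C4 lies inside the new ring and the C5=O is exocyclic, the mode of the aldol step of a Robinson annulation. The constitution is secured by the substrate, because the aldehyde on quaternary C6 has no α-hydrogen and can only be the acceptor, and the regioisomeric C2=C3 enol silane could only close a four-membered ring and returns the ketone on work-up. The new C5 centre is controlled by C1 through a chair transition state with the C1 chain equatorial and the silyl-activated C=O antiperiplanar to the enol C=C (open, non-chelated arrangement), which places the C5 oxygen equatorial and cis to the chain (C5 S). The step needs this cis relationship, and a monodentate silicon Lewis acid is chosen because a metal- or hydrogen-bond-bridged closed transition state would hold the carbonyl oxygen gauche to C3, that is axial and trans to the chain. Because the product is formed as its silyl ether it cannot undergo retro-aldol cleavage, so the kinetic ratio is kept, and the same silyl ether steers the next enolisation to C2.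

Step 10
Reactants: 14 ketol trimethylsilyl ether; 15 N,N-dimethylmethyleneiminium iodide (Eschenmoser's salt)
Product: 16 (2S,3R,5S)-2-[(dimethylamino)methyl]-4,4-dimethyl-3-[(3S)-3-methyl-3-(triethylsilyloxy)pent-4-en-1-yl]-5-(trimethylsilyloxy)cyclohexan-1-one
Conditions: LiN(i-Pr)2 (1.1 equiv), THF, −78 °C; then 15, −78 → 0 °C; used crude
Reagents that add atoms: none
Why: Kinetic deprotonation takes place at C2, remote from the bulky, inductively deactivating C5 silyloxy group (as in 3-silyloxycyclohexanones), and the enolate is aminomethylated anti to the C1 chain (Mannich reaction), giving a C2 centre that is erased in step 12.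

Step 11
Reactants: 16 Mannich base
Product: 18 (1S,3S,5R,6S)-6-[(dimethylamino)methyl]-4,4-dimethyl-5-[(3S)-3-methyl-3-(triethylsilyloxy)pent-4-en-1-yl]cyclohexane-1,3-diol, via silylated amino alcohol 17 (not isolated)
Conditions: LiBH(s-Bu)3, THF, −78 °C; then MeOH, K2CO3, rt
Reagents that add atoms: none
Why: The bulky borohydride attacks the C3 carbonyl of the conformationally anchored ring from the equatorial side, placing the new C3 hydroxyl axial and trans to the C1 chain and the C5 oxygen, and methanolysis then removes the C5 trimethylsilyl group while the tertiary triethylsilyl ether survives.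

Step 12
Reactants: 18 amino diol
Product: 20 (1S,3S,5S)-4,4-dimethyl-6-methylidene-5-[(3S)-3-methyl-3-(triethylsilyloxy)pent-4-en-1-yl]cyclohexane-1,3-diol, via amine N-oxide 19 (not isolated)
Conditions: mCPBA (1.05 equiv), K2CO3, CH2Cl2, −20 → 0 °C; filter through basic Al2O3; then DMSO–THF, 60 °C
Reagents that add atoms: 3-chloroperbenzoic acid, O=C(OO)c1cccc(Cl)c1
Why: N-Oxidation of the tertiary amine is much faster than epoxidation of the vinyl group, and the amine oxide undergoes syn (Cope) elimination through its only β-hydrogen, the one on C2, which can give nothing but the exocyclic C2 methylene.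

Step 13
Reactants: 20 allylic diol
Product: 22 {[(3S)-5-[(1S,3R,5R)-3,5-dibromo-2,2-dimethyl-6-methylidenecyclohexyl]-3-methylpent-1-en-3-yl]oxy}triethylsilane, via monobromide 21 (not isolated)
Conditions: PPh3 (3 equiv), CBr4 (3 equiv), 2,6-lutidine (1 equiv), CH2Cl2, −20 °C → rt, then 40 °C
Reagents that add atoms: carbon tetrabromide, BrC(Br)(Br)Br
Why: Twofold Appel bromination with inversion, in which the axial allylic C3 alkoxyphosphonium is displaced first by bromide from the open equatorial side (C3–Br cis to the chain), which clears the axial trajectory at C5 so that the equatorial C5 alkoxyphosphonium, lacking an antiperiplanar hydrogen for elimination, is then displaced to the axial bromide trans to the chain.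

Step 14
Reactants: 22 dibromide triethylsilyl ether
Product: 23 (3S)-5-[(1S,3R,5R)-3,5-dibromo-2,2-dimethyl-6-methylidenecyclohexyl]-3-methylpent-1-en-3-ol
Conditions: HF·pyridine, pyridine, THF, 0 °C → rt
Reagents that add atoms: none
Why: Buffered HF·pyridine cleaves the tertiary triethylsilyl ether by fluoride-assisted Si–O scission without the basic, nucleophilic fluoride that could attack the allylic bromide.

Compound list
1 | (S)-linalool, (3S)-3,7-dimethylocta-1,6-dien-3-ol | C=C[C@@](C)(O)CCC=C(C)C | starting material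
2 | triethyl{[(3S)-3,7-dimethylocta-1,6-dien-3-yl]oxy}silane | C=C[C@@](C)(O[Si](CC)(CC)CC)CCC=C(C)C | intermediate
3 | (4S)-4-methyl-4-(triethylsilyloxy)hex-5-enal | C=C[C@@](C)(O[Si](CC)(CC)CC)CCC=O | intermediate
4 | 1-(triphenylphosphoranylidene)propan-2-one | CC(=O)C=P(c1ccccc1)(c1ccccc1)c1ccccc1 | starting material
5 | (3E,7S)-7-methyl-7-(triethylsilyloxy)nona-3,8-dien-2-one | C=C[C@@](C)(O[Si](CC)(CC)CC)CC/C=C/C(C)=O | intermediate
6 | 2-methylpropanoyl chloride | CC(C)C(=O)Cl | starting material
7 | ethanethiol | CCS | starting material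
8 | S-ethyl 2-methylpropanethioate | CCSC(=O)C(C)C | intermediate
9 | {[1-(ethylsulfanyl)-2-methylprop-1-en-1-yl]oxy}trimethylsilane | CCSC(O[Si](C)(C)C)=C(C)C | intermediate
10 | S-ethyl (3R,6S)-2,2,6-trimethyl-3-(2-oxopropyl)-6-(triethylsilyloxy)oct-7-enethioate | C=C[C@@](C)(O[Si](CC)(CC)CC)CC[C@H](CC(C)=O)C(C)(C)C(=O)SCC | intermediate
11 | (3R,6S)-3-(2-hydroxypropyl)-2,2,6-trimethyl-6-(triethylsilyloxy)oct-7-en-1-ol, both epimers at the CH(OH)CH3 carbon | C=C[C@@](C)(O[Si](CC)(CC)CC)CC[C@H](CC(C)O)C(C)(C)CO | intermediate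
12 | (3R,6S)-2,2,6-trimethyl-3-(2-oxopropyl)-6-(triethylsilyloxy)oct-7-enal (δ-keto aldehyde, C1 set) | C=C[C@@](C)(O[Si](CC)(CC)CC)CC[C@H](CC(C)=O)C(C)(C)C=O | intermediate
13 | (3R,6S)-2,2,6-trimethyl-6-(triethylsilyloxy)-3-[2-(trimethylsilyloxy)prop-2-en-1-yl]oct-7-enal | C=C[C@@](C)(O[Si](CC)(CC)CC)CC[C@H](CC(=C)O[Si](C)(C)C)C(C)(C)C=O | intermediate (not isolated)
14 | (3S,5R)-4,4-dimethyl-5-[(3S)-3-methyl-3-(triethylsilyloxy)pent-4-en-1-yl]-3-(trimethylsilyloxy)cyclohexan-1-one (cis ketol as its C5 trimethylsilyl ether) | C=C[C@@](C)(O[Si](CC)(CC)CC)CC[C@@H]1CC(=O)C[C@H](O[Si](C)(C)C)C1(C)C | intermediate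
15 | N,N-dimethylmethyleneiminium iodide | C=[N+](C)C.[I-] | starting material
16 | (2S,3R,5S)-2-[(dimethylamino)methyl]-4,4-dimethyl-3-[(3S)-3-methyl-3-(triethylsilyloxy)pent-4-en-1-yl]-5-(trimethylsilyloxy)cyclohexan-1-one | C=C[C@@](C)(O[Si](CC)(CC)CC)CC[C@@H]1[C@@H](CN(C)C)C(=O)C[C@H](O[Si](C)(C)C)C1(C)C | intermediate
17 | (1S,2S,3R,5S)-2-[(dimethylamino)methyl]-4,4-dimethyl-3-[(3S)-3-methyl-3-(triethylsilyloxy)pent-4-en-1-yl]-5-(trimethylsilyloxy)cyclohexan-1-ol | C=C[C@@](C)(O[Si](CC)(CC)CC)CC[C@@H]1[C@@H](CN(C)C)[C@@H](O)C[C@H](O[Si](C)(C)C)C1(C)C | intermediate (not isolated)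
18 | (1S,3S,5R,6S)-6-[(dimethylamino)methyl]-4,4-dimethyl-5-[(3S)-3-methyl-3-(triethylsilyloxy)pent-4-en-1-yl]cyclohexane-1,3-diol | C=C[C@@](C)(O[Si](CC)(CC)CC)CC[C@@H]1[C@@H](CN(C)C)[C@@H](O)C[C@H](O)C1(C)C | intermediate
19 | N-oxide of 18 (same configuration, N,N-dimethylamine oxide on the CH2 at C2) | C=C[C@@](C)(O[Si](CC)(CC)CC)CC[C@@H]1[C@@H](C[N+](C)(C)[O-])[C@@H](O)C[C@H](O)C1(C)C | intermediate (not isolated)
20 | (1S,3S,5S)-4,4-dimethyl-6-methylidene-5-[(3S)-3-methyl-3-(triethylsilyloxy)pent-4-en-1-yl]cyclohexane-1,3-diol | C=C[C@@](C)(O[Si](CC)(CC)CC)CC[C@@H]1C(=C)[C@@H](O)C[C@H](O)C1(C)C | intermediate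
21 | (1S,3S,5R)-5-bromo-2,2-dimethyl-4-methylidene-3-[(3S)-3-methyl-3-(triethylsilyloxy)pent-4-en-1-yl]cyclohexan-1-ol | C=C[C@@](C)(O[Si](CC)(CC)CC)CC[C@@H]1C(=C)[C@H](Br)C[C@H](O)C1(C)C | intermediate (not isolated)
22 | {[(3S)-5-[(1S,3R,5R)-3,5-dibromo-2,2-dimethyl-6-methylidenecyclohexyl]-3-methylpent-1-en-3-yl]oxy}triethylsilane | C=C[C@@](C)(O[Si](CC)(CC)CC)CC[C@@H]1C(=C)[C@H](Br)C[C@@H](Br)C1(C)C | intermediate
23 | (3S)-5-[(1S,3R,5R)-3,5-dibromo-2,2-dimethyl-6-methylidenecyclohexyl]-3-methylpent-1-en-3-ol | C=C[C@@](C)(O)CC[C@@H]1C(=C)[C@H](Br)C[C@@H](Br)C1(C)C | target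

Total step count: 14. Longest linear sequence: 12 steps (from 1 through steps 1–3 and 6–14).

Steps most likely to fail

1. Step 9 (key step). Facial selectivity at C5 may erode: the synclinal, oxygen-axial arrangement or a chair with the C1 chain axial both lead to the C5 epimer, and the silyl triflate may also ionise the tertiary allylic silyl ether. The fallback sets out from 12 and comes back at 21; it sets C5 by hydride reduction instead of by the aldol. Compound 12 is cyclised under enamine catalysis (L-proline, DMSO, rt), whose hydrogen-bonded closed transition state should hold the aldehyde oxygen axial and give the C5-epimeric (trans) ketol F1; either epimer or a mixture serves, because C5 is reset later. Dianion formation (LiN(i-Pr)2, 2.2 equiv) and Eschenmoser's salt should give the Mannich base F2, LiBH(s-Bu)3 the amino diol F3, mCPBA the amine N-oxide F4 and heating the C5-epimeric allylic diol F5. Appel bromination at −20 °C with aqueous quench should convert only the allylic C3 hydroxyl and give the bromo alcohol F6. Dess–Martin oxidation should give the bromo ketone F7, in which the equatorial C1 chain and C3 bromine anchor the ring. NaBH4 at −78 °C, adding along the axial direction, should then give the equatorial C5 alcohol 21, which is brominated at C5 as in the second stage of step 13.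

2. Step 13. The displacement at the hindered C5 alkoxyphosphonium may stall, and during the wait bromide and phosphine may cause allylic transposition or epimerisation of the C3 bromide already in place. The fallback sets out from 20 and comes back at 22; it reverses the order of the two brominations. MnO2 should oxidise only the allylic C3 hydroxyl to the methylidene keto alcohol F8. With C3 trigonal the axial trajectory at C5 is open, and Appel bromination should give the axial C5 bromide, the bromo enone F9. Reduction with NaBH4/CeCl3·7H2O (Luche conditions, MeOH, −78 °C), whose axial approach to C3 is blocked by the syn-axial C5 bromine, should give the axial allylic alcohol F10. A final low-temperature Appel bromination with inversion at C3 should give 22.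

3. Step 6. Face discrimination at C1 may be insufficient if the achiral silyl-cation pathway competes with the boron catalyst. The fallback sets out from 3 and comes back at 11; it replaces Lewis-acid activation of the enone by iminium activation of an enal. Wittig reaction of 3 with (triphenylphosphoranylidene)acetaldehyde should give the (E)-enal F11. Organocatalytic Mukaiyama–Michael addition of 9 under a chiral imidazolidinone salt ((2S,5S)-5-benzyl-2-tert-butyl-3-methylimidazolidin-4-one trifluoroacetate or its enantiomer, whichever exposes the C1 Re face; CH2Cl2–H2O, −60 °C) should give the aldehyde thioester F12. MeMgBr at −78 °C should add to the aldehyde only and give the hydroxy thioester F13, and LiAlH4 then gives diol 11.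

Further compounds
F1 | step 9 | (3R,5R)-3-hydroxy-4,4-dimethyl-5-[(3S)-3-methyl-3-(triethylsilyloxy)pent-4-en-1-yl]cyclohexan-1-one | C=C[C@@](C)(O[Si](CC)(CC)CC)CC[C@@H]1CC(=O)C[C@@H](O)C1(C)C
F2 | step 9 | (2S,3R,5R)-2-[(dimethylamino)methyl]-5-hydroxy-4,4-dimethyl-3-[(3S)-3-methyl-3-(triethylsilyloxy)pent-4-en-1-yl]cyclohexan-1-one | C=C[C@@](C)(O[Si](CC)(CC)CC)CC[C@@H]1[C@@H](CN(C)C)C(=O)C[C@@H](O)C1(C)C
F3 | step 9 | (1S,3R,5R,6S)-6-[(dimethylamino)methyl]-4,4-dimethyl-5-[(3S)-3-methyl-3-(triethylsilyloxy)pent-4-en-1-yl]cyclohexane-1,3-diol | C=C[C@@](C)(O[Si](CC)(CC)CC)CC[C@@H]1[C@@H](CN(C)C)[C@@H](O)C[C@@H](O)C1(C)C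
F4 | step 9 | N-oxide of F3 (same configuration, N,N-dimethylamine oxide on the CH2 at C2) | C=C[C@@](C)(O[Si](CC)(CC)CC)CC[C@@H]1[C@@H](C[N+](C)(C)[O-])[C@@H](O)C[C@@H](O)C1(C)C
F5 | step 9 | (1S,3R,5S)-4,4-dimethyl-6-methylidene-5-[(3S)-3-methyl-3-(triethylsilyloxy)pent-4-en-1-yl]cyclohexane-1,3-diol | C=C[C@@](C)(O[Si](CC)(CC)CC)CC[C@@H]1C(=C)[C@@H](O)C[C@@H](O)C1(C)C
F6 | step 9 | (1R,3S,5R)-5-bromo-2,2-dimethyl-4-methylidene-3-[(3S)-3-methyl-3-(triethylsilyloxy)pent-4-en-1-yl]cyclohexan-1-ol | C=C[C@@](C)(O[Si](CC)(CC)CC)CC[C@@H]1C(=C)[C@H](Br)C[C@@H](O)C1(C)C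
F7 | step 9 | (3S,5R)-5-bromo-2,2-dimethyl-4-methylidene-3-[(3S)-3-methyl-3-(triethylsilyloxy)pent-4-en-1-yl]cyclohexan-1-one | C=C[C@@](C)(O[Si](CC)(CC)CC)CC[C@@H]1C(=C)[C@H](Br)CC(=O)C1(C)C
F8 | step 13 | (3S,5S)-5-hydroxy-4,4-dimethyl-2-methylidene-3-[(3S)-3-methyl-3-(triethylsilyloxy)pent-4-en-1-yl]cyclohexan-1-one | C=C[C@@](C)(O[Si](CC)(CC)CC)CC[C@@H]1C(=C)C(=O)C[C@H](O)C1(C)C
F9 | step 13 | (3R,5R)-5-bromo-4,4-dimethyl-2-methylidene-3-[(3S)-3-methyl-3-(triethylsilyloxy)pent-4-en-1-yl]cyclohexan-1-one | C=C[C@@](C)(O[Si](CC)(CC)CC)CC[C@@H]1C(=C)C(=O)C[C@@H](Br)C1(C)C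
F10 | step 13 | (1S,3R,5R)-5-bromo-4,4-dimethyl-2-methylidene-3-[(3S)-3-methyl-3-(triethylsilyloxy)pent-4-en-1-yl]cyclohexan-1-ol | C=C[C@@](C)(O[Si](CC)(CC)CC)CC[C@@H]1C(=C)[C@@H](O)C[C@@H](Br)C1(C)C
F11 | step 6 | (2E,6S)-6-methyl-6-(triethylsilyloxy)octa-2,7-dienal | C=C[C@@](C)(O[Si](CC)(CC)CC)CC/C=C/C=O
F12 | step 6 | S-ethyl (3R,6S)-2,2,6-trimethyl-3-(2-oxoethyl)-6-(triethylsilyloxy)oct-7-enethioate | C=C[C@@](C)(O[Si](CC)(CC)CC)CC[C@H](CC=O)C(C)(C)C(=O)SCC
F13 | step 6 | S-ethyl (3R,6S)-3-(2-hydroxypropyl)-2,2,6-trimethyl-6-(triethylsilyloxy)oct-7-enethioate, both carbinol epimers | C=C[C@@](C)(O[Si](CC)(CC)CC)CC[C@H](CC(C)O)C(C)(C)C(=O)SCC
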